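# Total synthesis of ludongnin H

**Retrosynthesis**
1. Ludongnin H (21) comes from C16 equilibration of keto-lactone 20. Ring D (the C8–C15 bond, bicyclo[3.2.1]octane) is closed last by acylation of the C8 lactone enolate with a C13-tethered Weinreb amide.
2. Spiro-δ-lactone 19 (the C9–C10 bond and the C10 quaternary centre) comes from an Fe–H (MHAT) 6-endo radical conjugate addition in ester 18. Ester 18 is the late union of alcohol 9 (A ring plus 6,19-epoxy methyl acetal) and acid 17 (ring C with the C13 side chain).
3. Alcohol 9 is built from 3-methylcyclohexenone: asymmetric 1,4-addition (C4), orthoformate C-alkylation (C5/C6), vinyl → C19 alcohol, cycloacetalisation, then ketone → allylic alcohol (C20). Acid 17 is built from cyclohexenone: Rh-catalysed 1,4-addition (C13), enol triflate and carbonylation (C8=C9 enoate), then side chain → Weinreb amide.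
4. Rings are formed in this order: A (already in 1), THF acetal (step 5), C (already in 10), lactone B with C9–C10 (step 17), D (step 18).

Assumption: C6 (anomeric) and C16 (α to the ketone) are thermodynamic centres set by equilibration. The ligand enantiomers in steps 1 and 9 are chosen to give the drawn absolute configuration.

## Route

**Step 1**
Reactants: 1 3-methylcyclohex-2-en-1-one
Product: 2 (3S)-trimethyl[(3-methyl-3-vinylcyclohex-1-en-1-yl)oxy]silane
Conditions: CH2=CHMgBr, CuBr·SMe2 (5 mol%), chiral ferrocenyl diphosphine L* (6 mol%), t-BuOMe, −78 °C; then TMSCl, −78 → 0 °C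
Reagents that add atoms: vinylmagnesium bromide C=C[Mg]Br; chlorotrimethylsilane C[Si](C)(C)Cl
Why: Cu-catalysed asymmetric conjugate addition to the β,β-disubstituted enone sets the C4 quaternary centre under ligand control. The enolate forms regiospecifically toward C5 and is trapped as the TMS enol ether.

**Step 2**
Reactants: 2 silyl enol ether
Product: 3 (3S)-2-(dimethoxymethyl)-3-methyl-3-vinylcyclohexan-1-one (C2 epimeric)
Conditions: HC(OMe)3, TMSOTf (10 mol%), CH2Cl2, −78 °C; NaHCO3 quench
Reagents that add atoms: trimethyl orthoformate COC(OC)OC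
Why: Mukaiyama-type addition of the enol ether to the dimethoxycarbenium ion puts C6 on C5 at the acetal oxidation level. The epimerisable C5 is fixed in step 5.

**Step 3**
Reactants: 3
Product: 4 (1R)-2-(dimethoxymethyl)-1-methyl-3-oxocyclohexane-1-carbaldehyde (C2 epimeric)
Conditions: O3, CH2Cl2/MeOH, NaHCO3, −78 °C; then Me2S
Reagents that add atoms: ozone [O-][O+]=O
Why: Ozonolysis cleaves the terminal vinyl group to the C19 aldehyde (C19 is the former vinyl CH). The ketone and dimethyl acetal are untouched and C4 is not disturbed.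

**Step 4**
Reactants: 4
Product: 5 (3R)-2-(dimethoxymethyl)-3-(hydroxymethyl)-3-methylcyclohexan-1-one (C2 epimeric)
Conditions: NaBH4, CH2Cl2/EtOH (1:1), −78 °C
Reagents that add atoms: none
Why: At low temperature NaBH4 reduces the aldehyde chemoselectively over the hindered ketone (aldehyde-selective borohydride reduction), giving C19–OH.

**Step 5**
Reactants: 5
Product: 6 cis-fused 3-methoxy-7a-methylhexahydro-2-benzofuran-4(1H)-one (single enantiomer, OMe exo, configuration as in SMILES)
Conditions: CSA (10 mol%), CH2Cl2, 40 °C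
Reagents that add atoms: none
Why: Acid-catalysed intramolecular transacetalisation by C19–OH closes the 6,19-epoxy methyl acetal with loss of MeOH. C5 epimerises through the ketone enol, so only the cis-fused 5/6 system accumulates, and the anomeric OMe settles exo (thermodynamic).

**Step 6**
Reactants: 6
Product: 7 enol triflate (C10(OTf)=C1)
Conditions: KHMDS, THF, −78 °C; then PhNTf2, −78 °C → rt
Reagents that add atoms: N-phenylbis(trifluoromethanesulfonimide) O=S(=O)(C(F)(F)F)N(c1ccccc1)S(=O)(=O)C(F)(F)F
Why: Kinetic deprotonation occurs at the unhindered C1 (C5–H is tertiary and flanked by quaternary C4). This places the alkene at C10=C1, as needed for the later HAT step.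

**Step 7**
Reactants: 7
Product: 8 methyl 3-methoxy-7a-methyl-1,3,3a,6,7,7a-hexahydro-2-benzofuran-4-carboxylate
Conditions: Pd(OAc)2 (5 mol%), PPh3 (10 mol%), CO (1 atm), Et3N, MeOH/DMF, 60 °C
Reagents that add atoms: carbon monoxide [C-]#[O+]; methanol CO
Why: Pd-catalysed methoxycarbonylation of the vinyl triflate supplies C20 as an α,β-unsaturated ester with no stereochemical change.

**Step 8**
Reactants: 8
Product: 9 (3-methoxy-7a-methyl-1,3,3a,6,7,7a-hexahydro-2-benzofuran-4-yl)methanol (A-ring fragment)
Conditions: DIBAL-H (2.5 equiv), CH2Cl2, −78 °C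
Reagents that add atoms: none
Why: 1,2-Reduction of the conjugated ester gives the allylic alcohol (C20–OH). The cyclic acetal survives at −78 °C.

**Step 9**
Reactants: 10 cyclohex-2-en-1-one
Product: 11 (R)-3-(prop-1-en-2-yl)cyclohexan-1-one
Conditions: K[CH2=C(Me)BF3], [Rh(cod)Cl]2 (2.5 mol%), BINAP (5.5 mol%; enantiomer giving R), toluene/H2O (10:1), 60 °C
Reagents that add atoms: potassium isopropenyltrifluoroborate C=C(C)[B-](F)(F)F.[K+]
Why: Rh-catalysed asymmetric 1,4-addition (Hayashi–Miyaura type) creates the C13 stereocentre.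

**Step 10**
Reactants: 11
Product: 12 (R)-5-(prop-1-en-2-yl)cyclohex-1-en-1-yl trifluoromethanesulfonate
Conditions: KHMDS, THF, −78 °C; then PhNTf2; chromatographic removal of the C8=C14 regioisomer
Reagents that add atoms: PhNTf2 O=S(=O)(C(F)(F)F)N(c1ccccc1)S(=O)(=O)C(F)(F)F
Why: Kinetic deprotonation at C9, the side remote from the C13 substituent, gives the C8=C9 enol triflate preferentially (about 3:1). The regioisomer is separated.

**Step 11**
Reactants: 12
Product: 13 methyl (R)-5-(prop-1-en-2-yl)cyclohex-1-ene-1-carboxylate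
Conditions: Pd(OAc)2, PPh3, CO (1 atm), Et3N, MeOH/DMF, 60 °C
Reagents that add atoms: carbon monoxide [C-]#[O+]; methanol CO
Why: Pd-catalysed methoxycarbonylation installs C7 on C8 as the conjugated ester, which is the acceptor alkene for step 17.

**Step 12**
Reactants: 13
Product: 14 methyl (5R)-5-(1-hydroxypropan-2-yl)cyclohex-1-ene-1-carboxylate (about 1:1 at C16)
Conditions: 9-BBN, THF, 0 °C → rt; then NaBO3·4H2O, THF/H2O
Reagents that add atoms: sodium peroxoborate (O-atom source) [Na+].OO[B-](O)(O)O
Why: Hydroboration of the 1,1-disubstituted alkene is faster than reduction of the enoate. Anti-Markovnikov placement gives the primary alcohol (C15–OH). C16 is created as an epimeric mixture, which is irrelevant because C16 is reset in step 19.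

**Step 13**
Reactants: 14
Product: 15 2-[(1R)-3-(methoxycarbonyl)cyclohex-3-en-1-yl]propanoic acid (C16 epimeric)
Conditions: TEMPO (10 mol%), NaClO2, NaOCl (cat.), MeCN/pH 6.7 phosphate buffer, 35 °C
Reagents that add atoms: sodium chlorite [Na+].[O-]Cl=O
Why: TEMPO/chlorite oxidation takes the primary alcohol to the carboxylic acid under mild conditions that leave the enoate intact.

**Step 14**
Reactants: 15
Product: 16 methyl (5R)-5-[1-(methoxy(methyl)amino)-1-oxopropan-2-yl]cyclohex-1-ene-1-carboxylate
Conditions: MeNH(OMe)·HCl, EDC·HCl, HOBt, i-Pr2NEt, CH2Cl2, 0 °C → rt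
Reagents that add atoms: N,O-dimethylhydroxylamine hydrochloride CONC.Cl
Why: Carbodiimide amide coupling forms the Weinreb amide that will become the C15 ketone.

**Step 15**
Reactants: 16
Product: 17 (5R)-5-[1-(methoxy(methyl)amino)-1-oxopropan-2-yl]cyclohex-1-ene-1-carboxylic acid (ring C fragment)
Conditions: LiOH·H2O, THF/MeOH/H2O, rt
Reagents that add atoms: lithium hydroxide [Li+].[OH-]
Why: Saponification of the unhindered methyl enoate goes selectively in the presence of the Weinreb amide, releasing the C7 acid.

**Step 16**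
Reactants: 9 allylic alcohol; 17 acid
Product: 18 ester: (3-methoxy-7a-methyl-hexahydro-2-benzofuran-4-yl)methyl 5-[1-(N-methoxy-N-methylamino)-1-oxopropan-2-yl]cyclohex-1-ene-1-carboxylate
Conditions: 2,4,6-Cl3C6H2COCl, Et3N, THF; then 9, DMAP, toluene, rt
Reagents that add atoms: none
Why: Yamaguchi esterification is the late fragment union. It joins C7 to O–C20, which sets up the tether for the radical cyclisation without touching any stereocentre.

**Step 17**
Reactants: 18
Product: 19 spiro-δ-lactone with the C9–C10 bond formed (C8–H and C16 unspecified)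
Conditions: Fe(acac)3 (1 equiv), PhSiH3 (3 equiv), EtOH, 60 °C, 0.01 M
Reagents that add atoms: none
Why: Fe–H hydrogen-atom transfer to the trisubstituted C1=C10 alkene gives the tertiary C10 radical (H goes to C1). It adds 6-endo, polarity-matched, to C9 of the tethered enoate, and the C8 α-ester radical is then reduced. C10 forms equatorially, anti to the axial C19 of the cis-fused THF. C9 is set with C10 delivered to the enoate face anti to the C13 side chain; the minor 9-epimer is removed chromatographically.

**Step 18**
Reactants: 19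
Product: 20 keto-lactone with the bicyclo[3.2.1]octane formed (C16 epimeric)
Conditions: LiHMDS (2.5 equiv), THF, −78 → 0 °C; NH4Cl quench
Reagents that add atoms: none
Why: Intramolecular Claisen-type acylation (5-enolexo-exo-trig): the lactone enolate at C8, the most acidic site, attacks the Weinreb amide, and the chelated tetrahedral intermediate collapses to the C15 ketone on workup. C8 is set by the ring constraint, since C15 must bond to the face carrying the C13 side chain, and C16 forms as a mixture.

**Step 19**
Reactants: 20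
Product: 21 ludongnin H
Conditions: DBU (20 mol%), toluene, 80 °C
Reagents that add atoms: none
Why: Enolisation at C16 equilibrates the α-methyl ketone to the more stable exo-methyl epimer, which is the target configuration (thermodynamic control). No other centre can epimerise: C8 is quaternary, and the acetal and lactone are base-stable.

## Compound list

1 | 3-methylcyclohex-2-en-1-one | CC1=CC(=O)CCC1 | starting material
2 | (3S)-trimethyl[(3-methyl-3-vinylcyclohex-1-en-1-yl)oxy]silane | C=C[C@]1(C)CCCC(O[Si](C)(C)C)=C1 | intermediate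
3 | (3S)-2-(dimethoxymethyl)-3-methyl-3-vinylcyclohexan-1-one (C2 epimeric) | COC(OC)C1C(=O)CCC[C@@]1(C)C=C | intermediate
4 | (1R)-2-(dimethoxymethyl)-1-methyl-3-oxocyclohexane-1-carbaldehyde (C2 epimeric) | COC(OC)C1C(=O)CCC[C@@]1(C)C=O | intermediate
5 | (3R)-2-(dimethoxymethyl)-3-(hydroxymethyl)-3-methylcyclohexan-1-one (C2 epimeric) | COC(OC)C1C(=O)CCC[C@@]1(C)CO | intermediate
6 | cis-3-methoxy-7a-methylhexahydro-2-benzofuran-4(1H)-one | CO[C@H]1OC[C@]2(C)CCCC(=O)[C@H]12 | intermediate
7 | enol triflate of 6 | CO[C@H]1OC[C@]2(C)CCC=C(OS(=O)(=O)C(F)(F)F)[C@H]12 | intermediate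
8 | methyl 3-methoxy-7a-methyl-1,3,3a,6,7,7a-hexahydro-2-benzofuran-4-carboxylate | CO[C@H]1OC[C@]2(C)CCC=C(C(=O)OC)[C@H]12 | intermediate
9 | (3-methoxy-7a-methyl-1,3,3a,6,7,7a-hexahydro-2-benzofuran-4-yl)methanol | CO[C@H]1OC[C@]2(C)CCC=C(CO)[C@H]12 | intermediate (A-ring fragment)
10 | cyclohex-2-en-1-one | O=C1C=CCCC1 | starting material
11 | (R)-3-(prop-1-en-2-yl)cyclohexan-1-one | CC(=C)[C@@H]1CCCC(=O)C1 | intermediate
12 | (R)-5-(prop-1-en-2-yl)cyclohex-1-en-1-yl triflate | CC(=C)[C@@H]1CCC=C(OS(=O)(=O)C(F)(F)F)C1 | intermediate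
13 | methyl (R)-5-(prop-1-en-2-yl)cyclohex-1-ene-1-carboxylate | CC(=C)[C@@H]1CCC=C(C(=O)OC)C1 | intermediate
14 | methyl (5R)-5-(1-hydroxypropan-2-yl)cyclohex-1-ene-1-carboxylate (C16 epimeric) | OCC(C)[C@@H]1CCC=C(C(=O)OC)C1 | intermediate
15 | 2-[(1R)-3-(methoxycarbonyl)cyclohex-3-en-1-yl]propanoic acid (C16 epimeric) | OC(=O)C(C)[C@@H]1CCC=C(C(=O)OC)C1 | intermediate
16 | methyl (5R)-5-[1-(methoxy(methyl)amino)-1-oxopropan-2-yl]cyclohex-1-ene-1-carboxylate | CON(C)C(=O)C(C)[C@@H]1CCC=C(C(=O)OC)C1 | intermediate
17 | (5R)-5-[1-(methoxy(methyl)amino)-1-oxopropan-2-yl]cyclohex-1-ene-1-carboxylic acid | CON(C)C(=O)C(C)[C@@H]1CCC=C(C(=O)O)C1 | intermediate (ring C fragment)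
18 | ester of 9 and 17 | CO[C@H]1OC[C@]2(C)CCC=C(COC(=O)C3=CCC[C@H](C3)C(C)C(=O)N(C)OC)[C@H]12 | intermediate
19 | spiro-δ-lactone (C9–C10 bonded; C8 and C16 unspecified) | CO[C@H]1OC[C@]2(C)CCC[C@]3(COC(=O)C4C[C@@H](CC[C@H]43)C(C)C(=O)N(C)OC)[C@H]12 | intermediate
20 | bicyclo[3.2.1] keto-lactone (C16 unspecified) | CO[C@H]1OC[C@]2(C)CCC[C@]3(COC(=O)[C@@]45C[C@@H](CC[C@H]43)C(C)C5=O)[C@H]12 | intermediate
21 | ludongnin H | CO[C@H]1OC[C@]2(C)CCC[C@]3(COC(=O)[C@@]45C[C@@H](CC[C@H]43)[C@H](C)C5=O)[C@H]12 | target

## Summary

Total steps: 19.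
Longest linear sequence: 12 steps (1→2→3→4→5→6→7→8→16→17→18→19).

**Three steps most likely to fail**
1. **Step 17 (MHAT 6-endo spirolactonisation).** The risks are the hindered quaternary C10 and the C9 diastereoselectivity relative to C13. Fallback: pre-assemble the bicyclo[3.2.1]octenone acceptor (C9=C11–C12=O, ring D closed first by the same Weinreb acylation). Couple it with 9 and close the lactone by 6-exo Fe–H addition onto the enone, where the two-carbon bridge fixes the face. Then remove the C12 ketone through its tosylhydrazone (catecholborane reduction).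
2. **Step 18 (bridgehead acylation of the hindered C8 enolate).** Fallback: reduce the Weinreb amide to the aldehyde with DIBAL-H and close ring D by intramolecular aldol of the lactone titanium enolate (TiCl4, Et3N). Then oxidise the C15 alcohol with Dess–Martin periodinane.
3. **Step 1 (asymmetric vinyl addition creating the C4 quaternary centre).** Fallback: CBS reduction of 1 to the (S)-allylic alcohol, conversion to its Bu3SnCH2 ether, and Still–Mitra [2,3]-Wittig rearrangement. This gives the C4 quaternary neopentyl carbinol (C19–OH) with chirality transfer. C5–C6 is then built by Ueno–Stork-type radical cyclisation of the derived bromomethyl ether onto the ring alkene, and the route converges on 5/6.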